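**Retrosynthetic overview**

1. Sarmentosumin D is cut at both CH2–ring A bonds: C8–CH2 (to ring D of the two-ring chain D–E) and C6–CH2 (to ring F of the three-ring chain F–G–H). This leaves a (2S)-7-O-benzyl-5-hydroxyflavanone (rings A, C, B) and two salicyl alcohols, and all three are joined in one flask.
2. Enabling feature: C6 and C8 are the only unsubstituted carbons of phloroglucinol-type ring A, each ortho or para to O1, O5 and O7. Each CH2 on ring A sits ortho to the phenolic OH of ring F or ring D, so both electrophiles are o-quinone methides.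
3. The order on ring A is set by the 7-O-benzyl group and the sequence of addition: trimer alcohol to C6 (next to the free 5-OH), then dimer alcohol to C8, the last open carbon. This second event forges the C8–CH2 bond between a C43 and a C14 fragment; hydrogenolysis ends the route.
4. Rings D–H come from one methoxy(formyl)phenylboronic acid by iterative benzylic Suzuki–Miyaura coupling, demethylation and reduction. The C2 centre comes from rhodium-catalysed asymmetric 1,4-addition of phenylboronic acid to a chromone.
5. No ring is built de novo: rings A and C are bought as 5,7-dihydroxychromone (ring C is saturated at C2–C3 in step 10), ring B as phenylboronic acid, rings D–H as two anisole-type building blocks.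

Key step: step 11

Assumption: the hydrogen-bonded 5-OH of the chromone is taken to be compatible with the base-free aqueous rhodium 1,4-addition, and 5,7-dihydroxychromone is taken as a catalogue chemical.

**Route**

Step 1
Reactants: 1 2-methoxybenzyl chloride; 2 (3-formyl-4-methoxyphenyl)boronic acid
Product: 3 2-methoxy-5-(2-methoxybenzyl)benzaldehyde
Conditions: Pd(PPh3)4 (cat.), K2CO3, DME/H2O, 80 °C
Reagents that add atoms: none
Why: Suzuki–Miyaura coupling of a benzylic chloride with an arylboronic acid (oxidative addition of zerovalent palladium into the C–Cl bond, transmetalation, reductive elimination) is a standard diarylmethane synthesis that tolerates the aldehyde and places the new CH2 para to the methoxy group of the boronic acid ring.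

Step 2
Reactants: 3 2-methoxy-5-(2-methoxybenzyl)benzaldehyde
Product: 4 2-hydroxy-5-(2-hydroxybenzyl)benzaldehyde
Conditions: BBr3, CH2Cl2, −78 to 0 °C; then H2O
Reagents that add atoms: none
Why: BBr3 cleaves both aryl methyl ethers by oxygen complexation and bromide attack on the methyl group (Lewis-acid ether cleavage), and the aldehyde is returned from its boron adduct on hydrolysis.

Step 3
Reactants: 4 2-hydroxy-5-(2-hydroxybenzyl)benzaldehyde
Product: 5 4-(2-hydroxybenzyl)-2-(hydroxymethyl)phenol (dimer alcohol; rings D and E)
Conditions: NaBH4, MeOH, 0 °C; neutral aqueous work-up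
Reagents that add atoms: none
Why: Sodium borohydride reduction of the salicylaldehyde gives the salicyl alcohol chemoselectively, and a neutral work-up keeps the acid-labile o-hydroxybenzyl alcohol from ionising early.

Step 4
Reactants: 3 2-methoxy-5-(2-methoxybenzyl)benzaldehyde
Product: 6 [2-methoxy-5-(2-methoxybenzyl)phenyl]methanol
Conditions: NaBH4, MeOH, 0 °C
Reagents that add atoms: none
Why: Sodium borohydride reduction converts the aldehyde into the primary benzylic alcohol needed for chain extension and leaves the aryl methyl ethers untouched.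

Step 5
Reactants: 6 [2-methoxy-5-(2-methoxybenzyl)phenyl]methanol
Product: 7 2-(bromomethyl)-1-methoxy-4-(2-methoxybenzyl)benzene
Conditions: PBr3, CH2Cl2, 0 °C
Reagents that add atoms: phosphorus tribromide, BrP(Br)Br
Why: PBr3 turns the primary benzylic alcohol into the bromide by SN2 displacement of an activated phosphite ester, conditions under which anisole-type ethers and the diarylmethane are inert.

Step 6
Reactants: 7 2-(bromomethyl)-1-methoxy-4-(2-methoxybenzyl)benzene; 2 (3-formyl-4-methoxyphenyl)boronic acid
Product: 8 2-methoxy-5-{[2-methoxy-5-(2-methoxybenzyl)phenyl]methyl}benzaldehyde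
Conditions: Pd(PPh3)4 (cat.), K2CO3, DME/H2O, 80 °C
Reagents that add atoms: none
Why: A second benzylic Suzuki–Miyaura coupling with the same boronic acid adds the formyl-bearing precursor of ring F, with the new CH2 again para to its methoxy group and the formyl group ortho to it.

Step 7
Reactants: 8 2-methoxy-5-{[2-methoxy-5-(2-methoxybenzyl)phenyl]methyl}benzaldehyde
Product: 9 2-hydroxy-5-{[2-hydroxy-5-(2-hydroxybenzyl)phenyl]methyl}benzaldehyde
Conditions: BBr3, CH2Cl2, −78 to 0 °C; then H2O
Reagents that add atoms: none
Why: BBr3 cleaves all three aryl methyl ethers by the same Lewis-acid ether cleavage as in step 2, the diarylmethane links and the aldehyde being stable to it.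

Step 8
Reactants: 9 2-hydroxy-5-{[2-hydroxy-5-(2-hydroxybenzyl)phenyl]methyl}benzaldehyde
Product: 10 2-(hydroxymethyl)-4-{[2-hydroxy-5-(2-hydroxybenzyl)phenyl]methyl}phenol (trimer alcohol; rings F, G and H)
Conditions: NaBH4, MeOH, 0 °C; neutral aqueous work-up
Reagents that add atoms: none
Why: Sodium borohydride reduction of the salicylaldehyde gives the second salicyl alcohol, again with a neutral work-up to keep the o-quinone methide precursor intact.

Step 9
Reactants: 11 5,7-dihydroxy-4H-chromen-4-one
Product: 12 7-(benzyloxy)-5-hydroxy-4H-chromen-4-one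
Conditions: BnBr, K2CO3, acetone, 50 °C
Reagents that add atoms: benzyl bromide, BrCc1ccccc1
Why: Williamson etherification occurs at the acidic, unchelated 7-OH only, because the 5-OH is held in a hydrogen bond to the C4 carbonyl and is far less nucleophilic under carbonate conditions.

Step 10
Reactants: 12 7-(benzyloxy)-5-hydroxy-4H-chromen-4-one; 13 phenylboronic acid
Product: 14 (2S)-7-(benzyloxy)-5-hydroxy-2-phenylchroman-4-one
Conditions: [Rh(OH)(cod)]2 (cat.), (S)-MeO-F12-BIPHEP [(S)-6,6'-dimethoxy-2,2'-bis{bis(3,4,5-trifluorophenyl)phosphino}-1,1'-biphenyl] (cat.), toluene/H2O, 25–40 °C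
Reagents that add atoms: none
Why: Hayashi–Miyaura reaction on a chromone, in which the phenyl–rhodium species (monovalent rhodium) bearing the electron-poor atropisomeric bisphosphine inserts the C2=C3 double bond on one face and hydrolysis of the resulting oxa-π-allyl complex gives the flavanone, the (S)-ligand being expected by the quadrant model used for cyclic enones to give the (2S) centre (the ligand antipode is taken if the observed sense is opposite).

Step 11
Reactants: 14 (2S)-7-(benzyloxy)-5-hydroxy-2-phenylchroman-4-one; 10 2-(hydroxymethyl)-4-{[2-hydroxy-5-(2-hydroxybenzyl)phenyl]methyl}phenol; 5 4-(2-hydroxybenzyl)-2-(hydroxymethyl)phenol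
Product: 16 (2S)-7-(benzyloxy)-5-hydroxy-8-{[2-hydroxy-5-(2-hydroxybenzyl)phenyl]methyl}-6-[(2-hydroxy-5-{[2-hydroxy-5-(2-hydroxybenzyl)phenyl]methyl}phenyl)methyl]-2-phenylchroman-4-one, via C6-benzylated flavanone 15 (not isolated)
Conditions: ZnCl2, 1,4-dioxane, 80 °C; 10 (1.0 equiv) added slowly, then 5 (1.3 equiv) added slowly
Reagents that add atoms: none
Why: ZnCl2 ionises the benzylic C–OH of a salicyl alcohol, assisted by its ortho phenol, to a zinc-bound o-quinone methide (first from 10, then from 5); the electron-rich ring A of the flavanone adds to its CH2 terminus in a Friedel–Crafts-type conjugate addition and proton loss restores both aromatic rings, the second event forming the C8–CH2 bond to ring D between fragment 15 and fragment 5. The closest known reaction type is the ZnCl2-mediated 2-hydroxybenzylation of 5,7-dioxygenated flavanones by 2-hydroxybenzyl alcohols, run here twice in one flask with two different alcohols. No ring is closed and no stereocentre is formed; C2 is remote from the reacting sites and the base-free medium should avoid the phenoxide-driven opening of ring C that would racemise it. The selectivity needed is C6 before C8 in the first addition: C6 lies ortho to the free 5-OH (zinc phenoxide) and should be attacked first, as in the C6-selective halogenation of 5-hydroxy-7-alkoxyflavonoids, whereas C8 is flanked by the 7-O-benzyl ether and O1; once C6 is filled, C8 is the only open carbon of ring A, so the position of the second bond is fixed by the substrate. Chemoselectivity for ring A over the mono-oxygenated side-chain rings rests on its three oxygen donors and on slow addition of each alcohol, which keeps the quinone methide concentration low.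

Step 12
Reactants: 16 (2S)-7-(benzyloxy)-5-hydroxy-8-{[2-hydroxy-5-(2-hydroxybenzyl)phenyl]methyl}-6-[(2-hydroxy-5-{[2-hydroxy-5-(2-hydroxybenzyl)phenyl]methyl}phenyl)methyl]-2-phenylchroman-4-one
Product: 17 sarmentosumin D [(2S)-5,7-dihydroxy-8-{[2-hydroxy-5-(2-hydroxybenzyl)phenyl]methyl}-6-[(2-hydroxy-5-{[2-hydroxy-5-(2-hydroxybenzyl)phenyl]methyl}phenyl)methyl]-2-phenylchroman-4-one]
Conditions: H2 (1 atm), Pd/C, EtOAc/MeOH, 25 °C
Reagents that add atoms: none
Why: Hydrogenolysis of the aryl benzyl ether over palladium proceeds under conditions that should leave the hydrogen-bonded aryl ketone, the diarylmethane links and the C2 centre untouched, and unveils the 7-OH to give the target.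

**Compound list**

1 | 2-methoxybenzyl chloride | COc1ccccc1CCl | starting material
2 | (3-formyl-4-methoxyphenyl)boronic acid | COc1ccc(B(O)O)cc1C=O | starting material
3 | 2-methoxy-5-(2-methoxybenzyl)benzaldehyde | COc1ccc(Cc2ccccc2OC)cc1C=O | intermediate
4 | 2-hydroxy-5-(2-hydroxybenzyl)benzaldehyde | O=Cc1cc(Cc2ccccc2O)ccc1O | intermediate
5 | 4-(2-hydroxybenzyl)-2-(hydroxymethyl)phenol (dimer alcohol) | OCc1cc(Cc2ccccc2O)ccc1O | intermediate
6 | [2-methoxy-5-(2-methoxybenzyl)phenyl]methanol | COc1ccc(Cc2ccccc2OC)cc1CO | intermediate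
7 | 2-(bromomethyl)-1-methoxy-4-(2-methoxybenzyl)benzene | COc1ccc(Cc2ccccc2OC)cc1CBr | intermediate
8 | 2-methoxy-5-{[2-methoxy-5-(2-methoxybenzyl)phenyl]methyl}benzaldehyde | COc1ccc(Cc2cc(Cc3ccccc3OC)ccc2OC)cc1C=O | intermediate
9 | 2-hydroxy-5-{[2-hydroxy-5-(2-hydroxybenzyl)phenyl]methyl}benzaldehyde | O=Cc1cc(Cc2cc(Cc3ccccc3O)ccc2O)ccc1O | intermediate
10 | 2-(hydroxymethyl)-4-{[2-hydroxy-5-(2-hydroxybenzyl)phenyl]methyl}phenol (trimer alcohol) | OCc1cc(Cc2cc(Cc3ccccc3O)ccc2O)ccc1O | intermediate
11 | 5,7-dihydroxy-4H-chromen-4-one | O=c1ccoc2cc(O)cc(O)c12 | starting material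
12 | 7-(benzyloxy)-5-hydroxy-4H-chromen-4-one | O=c1ccoc2cc(OCc3ccccc3)cc(O)c12 | intermediate
13 | phenylboronic acid | OB(O)c1ccccc1 | starting material
14 | (2S)-7-(benzyloxy)-5-hydroxy-2-phenylchroman-4-one | O=C1C[C@@H](c2ccccc2)Oc2cc(OCc3ccccc3)cc(O)c21 | intermediate
15 | (2S)-7-(benzyloxy)-5-hydroxy-6-[(2-hydroxy-5-{[2-hydroxy-5-(2-hydroxybenzyl)phenyl]methyl}phenyl)methyl]-2-phenylchroman-4-one | O=C1C[C@@H](c2ccccc2)Oc2cc(OCc3ccccc3)c(Cc3cc(Cc4cc(Cc5ccccc5O)ccc4O)ccc3O)c(O)c21 | intermediate
16 | (2S)-7-(benzyloxy)-5-hydroxy-8-{[2-hydroxy-5-(2-hydroxybenzyl)phenyl]methyl}-6-[(2-hydroxy-5-{[2-hydroxy-5-(2-hydroxybenzyl)phenyl]methyl}phenyl)methyl]-2-phenylchroman-4-one | O=C1C[C@@H](c2ccccc2)Oc2c(Cc3cc(Cc4ccccc4O)ccc3O)c(OCc3ccccc3)c(Cc3cc(Cc4cc(Cc5ccccc5O)ccc4O)ccc3O)c(O)c21 | intermediate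
17 | sarmentosumin D | O=C1C[C@@H](c2ccccc2)Oc2c(Cc3cc(Cc4ccccc4O)ccc3O)c(O)c(Cc3cc(Cc4cc(Cc5ccccc5O)ccc4O)ccc3O)c(O)c21 | target

**Step count and risks**

Total step count: 12. Longest linear sequence: 8 steps (steps 1, 4, 5, 6, 7, 8, 11, 12).

Risk 1, step 11. Discrimination between C6 and C8 in the first alkylation may be incomplete, the quinone methides may self-condense on the side-chain phenol rings, and prolonged Lewis-acid heating may erode the C2 configuration through reversible opening of ring C. The fallback sets out from 5 and returns to the route at 17; it fixes the C8 chain before ring C exists. Dimer alcohol 5 is coupled (ZnCl2, 1,4-dioxane, 80 °C) with purchased 1-[2,4-bis(benzyloxy)-6-hydroxyphenyl]ethanone (CC(=O)c1c(O)cc(OCc2ccccc2)cc1OCc1ccccc1). In this ketone the carbon between the free hydroxyl and one benzyl ether is open to attack, while the other free carbon is buried between two benzyl ethers. The coupling should give 1-[4,6-bis(benzyloxy)-2-hydroxy-3-{[2-hydroxy-5-(2-hydroxybenzyl)phenyl]methyl}phenyl]ethanone F1. Claisen formylation and cyclodehydration (HCO2Et, NaH, THF; then HCl, MeOH) should give 5,7-bis(benzyloxy)-8-{[2-hydroxy-5-(2-hydroxybenzyl)phenyl]methyl}-4H-chromen-4-one F2, in which the side chain must sit at C8 because only the free hydroxyl can become O1. Addition of 13 under the conditions of step 10 should give (2S)-5,7-bis(benzyloxy)-8-{[2-hydroxy-5-(2-hydroxybenzyl)phenyl]methyl}-2-phenylchroman-4-one F3. Hydrogenolysis (H2, Pd/C) should give (2S)-5,7-dihydroxy-8-{[2-hydroxy-5-(2-hydroxybenzyl)phenyl]methyl}-2-phenylchroman-4-one F4. ZnCl2-mediated coupling of F4 with 10 at C6, the sole open carbon of ring A, then gives 17.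

Risk 2, step 10. Insertion into the electron-rich, chelated chromone may be slow, so that protodeboronation of 13 outruns the 1,4-addition, or facial discrimination may be insufficient. The fallback takes the stereocentre from the chiral pool: it sets out not from a numbered compound but from purchased natural (2S)-5,7-dihydroxy-2-phenylchroman-4-one (O=C1C[C@@H](c2ccccc2)Oc2cc(O)cc(O)c21) and returns at 14. Selective 7-O-benzylation (BnBr, K2CO3, acetone, 25 °C) under the mild carbonate conditions of step 9 should give 14 directly, so that 11, 12 and 13 are not needed; this fallback makes no compound outside the list (F0).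

Risk 3, step 12. Hydrogenolysis of a benzyl ether flanked on both sides may be slow, which gives time for reductive opening of ring C at the benzylic C2–O1 bond or reduction of the ketone. The fallback sets out from 15 and returns at 17; it removes the benzyl group before the second alkylation. Step 11 is stopped after the first addition and 15 is isolated. Hydrogenolysis at this stage, where the benzyl ether has only one ortho substituent, should give (2S)-5,7-dihydroxy-6-[(2-hydroxy-5-{[2-hydroxy-5-(2-hydroxybenzyl)phenyl]methyl}phenyl)methyl]-2-phenylchroman-4-one F5. ZnCl2-mediated coupling of F5 with 5 then occurs at C8, the only open carbon of ring A and now ortho to the free 7-OH, to give 17 with no protecting group left to remove.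

**Further compounds**

F1 | step 11 | 1-[4,6-bis(benzyloxy)-2-hydroxy-3-{[2-hydroxy-5-(2-hydroxybenzyl)phenyl]methyl}phenyl]ethanone | CC(=O)c1c(O)c(Cc2cc(Cc3ccccc3O)ccc2O)c(OCc2ccccc2)cc1OCc1ccccc1
F2 | step 11 | 5,7-bis(benzyloxy)-8-{[2-hydroxy-5-(2-hydroxybenzyl)phenyl]methyl}-4H-chromen-4-one | O=c1ccoc2c(Cc3cc(Cc4ccccc4O)ccc3O)c(OCc3ccccc3)cc(OCc3ccccc3)c12
F3 | step 11 | (2S)-5,7-bis(benzyloxy)-8-{[2-hydroxy-5-(2-hydroxybenzyl)phenyl]methyl}-2-phenylchroman-4-one | O=C1C[C@@H](c2ccccc2)Oc2c(Cc3cc(Cc4ccccc4O)ccc3O)c(OCc3ccccc3)cc(OCc3ccccc3)c21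
F4 | step 11 | (2S)-5,7-dihydroxy-8-{[2-hydroxy-5-(2-hydroxybenzyl)phenyl]methyl}-2-phenylchroman-4-one | O=C1C[C@@H](c2ccccc2)Oc2c(Cc3cc(Cc4ccccc4O)ccc3O)c(O)cc(O)c21
F0 | step 10 | none | none
F5 | step 12 | (2S)-5,7-dihydroxy-6-[(2-hydroxy-5-{[2-hydroxy-5-(2-hydroxybenzyl)phenyl]methyl}phenyl)methyl]-2-phenylchroman-4-one | O=C1C[C@@H](c2ccccc2)Oc2cc(O)c(Cc3cc(Cc4cc(Cc5ccccc5O)ccc4O)ccc3O)c(O)c21
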